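**Plan**
Enabling feature: in ring C the tertiary carbinol C3 (bearing ring B) is bonded directly to the C4 ketone (attached to C4a of ring A). C3–C4 is therefore an acyloin bond, and O1–C2 links both carbons within a six-atom chain, so C4 can come from a ring-A aldehyde used as an acyl anion and C3 from a ring-B aryl ketone.
Cuts in retrosynthetic order: the O5 and O4' silyl masks; C3–C4 (opens ring C); O1–C2 (separates the ring-A half from the ring-B half); then Cα–Br, O2'–CH3 and C3'–prenyl on ring B and O7–CH3 on ring A.
Starting materials: 2,4,6-trihydroxybenzaldehyde 1, 2,4-dihydroxyacetophenone 2 and prenyl bromide 3.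
Forward order: rings A and B are bought; ring B is functionalised, the halves are joined through O1–C2, and ring C, the only ring made, is closed last at C3–C4.
Stereochemistry: the single stereocentre C3 (S) is set in the ring closure by a chiral aminoindanol-derived triazolylidene. It is quaternary and cannot epimerise in the final desilylation.

Key step: step 8

Assumption: the facial sense of the aminoindanol-derived carbene toward this ortho-methoxyaryl ketone is taken from the usual shielding model; if the configuration check on the cyclised ketol shows the 3R series, the equally commercial (5aR,10bS) salt replaces the (5aS,10bR) salt and nothing else changes.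

**Step 1**
Reactants: 1 2,4,6-trihydroxybenzaldehyde
Product: 4 2,6-dihydroxy-4-methoxybenzaldehyde
Conditions: Me2SO4 (1.0 equiv), K2CO3 (1.0 equiv), acetone, 0 °C to rt
Reagents that add atoms: dimethyl sulfate, COS(=O)(=O)OC
Why: Williamson-type O-methylation with one equivalent each of base and electrophile should take the para hydroxyl, which is the most acidic one and the only one outside the hydrogen-bond chelate with the formyl oxygen.

**Step 2**
Reactants: 2 2,4-dihydroxyacetophenone; 3 prenyl bromide (1-bromo-3-methylbut-2-ene)
Product: 5 1-[2,4-dihydroxy-3-(3-methylbut-2-en-1-yl)phenyl]ethan-1-one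
Conditions: KOH (2 equiv), H2O, 0 °C to rt
Reagents that add atoms: none
Why: Direct C-alkylation of the ambident resorcinolate in water, where the solvated oxygens are poor nucleophiles, should place the prenyl group by SN2 at C3, the carbon activated by both flanking oxygens, with isomeric products removed by chromatography.

**Step 3**
Reactants: 5 1-[2,4-dihydroxy-3-(3-methylbut-2-en-1-yl)phenyl]ethan-1-one
Product: 6 1-[2-hydroxy-3-(3-methylbut-2-en-1-yl)-4-(triisopropylsilyloxy)phenyl]ethan-1-one
Conditions: TIPSCl, imidazole, DMF, 0 °C to rt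
Reagents that add atoms: triisopropylsilyl chloride, CC(C)[Si](Cl)(C(C)C)C(C)C
Why: Imidazole-promoted phenol silylation should occur only at O4 because O2–H is locked in the chelate with the acetyl group, and the bulky TIPS ether is chosen because it has to survive two later carbonate-mediated alkylations.

**Step 4**
Reactants: 6 1-[2-hydroxy-3-(3-methylbut-2-en-1-yl)-4-(triisopropylsilyloxy)phenyl]ethan-1-one
Product: 7 1-[2-methoxy-3-(3-methylbut-2-en-1-yl)-4-(triisopropylsilyloxy)phenyl]ethan-1-one
Conditions: MeI (excess), K2CO3, dry acetone, 50 °C (sealed vessel)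
Reagents that add atoms: iodomethane, CI
Why: Williamson methylation of a chelated ortho-acyl phenol under anhydrous carbonate conditions is standard, and the only other phenolic oxygen is blocked as a hindered silyl ether that dry K2CO3 should not cleave.

**Step 5**
Reactants: 7 1-[2-methoxy-3-(3-methylbut-2-en-1-yl)-4-(triisopropylsilyloxy)phenyl]ethan-1-one
Product: 9 2-bromo-1-[2-methoxy-3-(3-methylbut-2-en-1-yl)-4-(triisopropylsilyloxy)phenyl]ethan-1-one, via trimethylsilyl enol ether 8 (not isolated)
Conditions: TMSOTf, Et3N, CH2Cl2, 0 °C; then NBS, −78 °C to 0 °C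
Reagents that add atoms: N-bromosuccinimide, O=C1CCC(=O)N1Br; trimethylsilyl triflate, C[Si](C)(C)OS(=O)(=O)C(F)(F)F (its silyl group is present in 8 only)
Why: Soft enolisation followed by electrophilic bromination of the silyl enol ether puts bromine on Cα because the enol ether is by far the most nucleophilic π system present, so the prenyl alkene and the arene should be spared, which direct bromination of the ketone with Br2 or CuBr2 would not ensure.

**Step 6**
Reactants: 4 2,6-dihydroxy-4-methoxybenzaldehyde (1.5 equiv); 9 2-bromo-1-[2-methoxy-3-(3-methylbut-2-en-1-yl)-4-(triisopropylsilyloxy)phenyl]ethan-1-one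
Product: 10 2-hydroxy-4-methoxy-6-{2-[2-methoxy-3-(3-methylbut-2-en-1-yl)-4-(triisopropylsilyloxy)phenyl]-2-oxoethoxy}benzaldehyde
Conditions: K2CO3 (1.2 equiv), acetone, 0 °C to rt
Reagents that add atoms: none
Why: Williamson ether synthesis at a highly reactive α-bromo ketone gives one product from either hydroxyl of the symmetric diol, and the remaining chelated phenol(ate) of 10 deactivates the aldehyde and is a poor nucleophile, which together with the buffering excess of acidic 4 should hold back both aldol condensation (Rap–Stoermer path) and a second alkylation.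

**Step 7**
Reactants: 10 2-hydroxy-4-methoxy-6-{2-[2-methoxy-3-(3-methylbut-2-en-1-yl)-4-(triisopropylsilyloxy)phenyl]-2-oxoethoxy}benzaldehyde
Product: 11 2-(tert-butyldimethylsilyloxy)-4-methoxy-6-{2-[2-methoxy-3-(3-methylbut-2-en-1-yl)-4-(triisopropylsilyloxy)phenyl]-2-oxoethoxy}benzaldehyde
Conditions: TBSCl, imidazole, DMAP (cat.), DMF, rt
Reagents that add atoms: tert-butyldimethylsilyl chloride, CC(C)(C)[Si](C)(C)Cl
Why: Imidazole-promoted phenol silylation uses a base too weak to enolise the ketone, removes the acidic chelating OH that would quench the carbene and deactivate the aldehyde, and uses the smaller TBS group to limit crowding next to the reacting formyl carbon.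

**Step 8**
Reactants: 11 2-(tert-butyldimethylsilyloxy)-4-methoxy-6-{2-[2-methoxy-3-(3-methylbut-2-en-1-yl)-4-(triisopropylsilyloxy)phenyl]-2-oxoethoxy}benzaldehyde
Product: 12 (3S)-5-(tert-butyldimethylsilyloxy)-3-hydroxy-7-methoxy-3-[2-methoxy-3-(3-methylbut-2-en-1-yl)-4-(triisopropylsilyloxy)phenyl]-2,3-dihydro-4H-chromen-4-one
Conditions: (5aS,10bR)-2-(pentafluorophenyl)-5a,10b-dihydro-4H,6H-indeno[2,1-b][1,2,4]triazolo[4,3-d][1,4]oxazin-2-ium tetrafluoroborate (20 mol %), Et3N (20 mol %), 4 Å MS, toluene, 25 °C, Ar
Reagents that add atoms: none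
Why: The carbene freed by Et3N adds to the formyl carbon of 11 and proton transfer gives the Breslow enaminol, whose former aldehyde carbon (C4) is now nucleophilic and attacks the tethered ketone carbon (C3), after which collapse of the adduct restores the C4 carbonyl and releases the carbene. This is the carbene-catalysed intramolecular crossed aldehyde–ketone benzoin reaction, established for 2-(2-oxoalkoxy)benzaldehydes, which it converts into 3-hydroxychroman-4-ones. Ring C closes in the 6-exo-trig mode, with C4, C4a, C8a, O1, C2 and C3 in the ring and the ketone oxygen outside it. C3 is controlled by the catalyst: the indane wall covers one face of the enaminol, the enol O–H binds the ketone oxygen and ring B has to point away from the N-aryl group, so only one face of the ketone is exposed. Chemoselectivity comes from the substrate, since only the aldehyde has the C–H needed for umpolung, the ketone is the only acceptor within reach, and the two ortho substituents of the aldehyde disfavour intermolecular homo-benzoin coupling. The acidic N-C6F5 azolium needs only a tertiary amine, which should be too weak to enolise the OCH2 ketone at a competitive rate, so aldol condensation to the 2-aroylbenzofuran should stay minor.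

**Step 9**
Reactants: 12 (3S)-5-(tert-butyldimethylsilyloxy)-3-hydroxy-7-methoxy-3-[2-methoxy-3-(3-methylbut-2-en-1-yl)-4-(triisopropylsilyloxy)phenyl]-2,3-dihydro-4H-chromen-4-one
Product: 13 (3S)-3,5-dihydroxy-3-[4-hydroxy-2-methoxy-3-(3-methylbut-2-en-1-yl)phenyl]-7-methoxy-2,3-dihydro-4H-chromen-4-one (target)
Conditions: Bu4NF (2.5 equiv), AcOH (3 equiv), THF, 0 °C
Reagents that add atoms: none
Why: Fluoride cleavage of aryl silyl ethers is fast at 0 °C, the acetic acid buffer protonates the phenoxides at once so that retro-benzoin, α-ketol shift and dehydration to the isoflavone should not start, and neither the quaternary C3 nor the prenyl group is touched.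

**Compound list**
1 | 2,4,6-trihydroxybenzaldehyde | O=Cc1c(O)cc(O)cc1O | starting material
2 | 2,4-dihydroxyacetophenone | CC(=O)c1ccc(O)cc1O | starting material
3 | prenyl bromide (1-bromo-3-methylbut-2-ene) | CC(C)=CCBr | starting material
4 | 2,6-dihydroxy-4-methoxybenzaldehyde | COc1cc(O)c(C=O)c(O)c1 | intermediate
5 | 1-[2,4-dihydroxy-3-(3-methylbut-2-en-1-yl)phenyl]ethan-1-one | CC(=O)c1ccc(O)c(CC=C(C)C)c1O | intermediate
6 | 1-[2-hydroxy-3-(3-methylbut-2-en-1-yl)-4-(triisopropylsilyloxy)phenyl]ethan-1-one | CC(=O)c1ccc(O[Si](C(C)C)(C(C)C)C(C)C)c(CC=C(C)C)c1O | intermediate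
7 | 1-[2-methoxy-3-(3-methylbut-2-en-1-yl)-4-(triisopropylsilyloxy)phenyl]ethan-1-one | CC(=O)c1ccc(O[Si](C(C)C)(C(C)C)C(C)C)c(CC=C(C)C)c1OC | intermediate
8 | trimethylsilyl enol ether of 7 (1-aryl-1-(trimethylsilyloxy)ethene, not isolated) | C=C(O[Si](C)(C)C)c1ccc(O[Si](C(C)C)(C(C)C)C(C)C)c(CC=C(C)C)c1OC | intermediate
9 | 2-bromo-1-[2-methoxy-3-(3-methylbut-2-en-1-yl)-4-(triisopropylsilyloxy)phenyl]ethan-1-one | BrCC(=O)c1ccc(O[Si](C(C)C)(C(C)C)C(C)C)c(CC=C(C)C)c1OC | intermediate
10 | 2-hydroxy-4-methoxy-6-{2-[2-methoxy-3-(3-methylbut-2-en-1-yl)-4-(triisopropylsilyloxy)phenyl]-2-oxoethoxy}benzaldehyde | COc1cc(O)c(C=O)c(c1)OCC(=O)c1ccc(O[Si](C(C)C)(C(C)C)C(C)C)c(CC=C(C)C)c1OC | intermediate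
11 | 2-(tert-butyldimethylsilyloxy)-4-methoxy-6-{2-[2-methoxy-3-(3-methylbut-2-en-1-yl)-4-(triisopropylsilyloxy)phenyl]-2-oxoethoxy}benzaldehyde | COc1cc(O[Si](C)(C)C(C)(C)C)c(C=O)c(c1)OCC(=O)c1ccc(O[Si](C(C)C)(C(C)C)C(C)C)c(CC=C(C)C)c1OC | intermediate
12 | (3S)-5-(tert-butyldimethylsilyloxy)-3-hydroxy-7-methoxy-3-[2-methoxy-3-(3-methylbut-2-en-1-yl)-4-(triisopropylsilyloxy)phenyl]-2,3-dihydro-4H-chromen-4-one | COc1cc(O[Si](C)(C)C(C)(C)C)c2c(c1)OC[C@@](O)(c1ccc(O[Si](C(C)C)(C(C)C)C(C)C)c(CC=C(C)C)c1OC)C2=O | intermediate
13 | (3S)-3,5-dihydroxy-3-[4-hydroxy-2-methoxy-3-(3-methylbut-2-en-1-yl)phenyl]-7-methoxy-2,3-dihydro-4H-chromen-4-one | COc1cc(O)c2c(c1)OC[C@@](O)(c1ccc(O)c(CC=C(C)C)c1OC)C2=O | target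

Total step count: 9. Longest linear sequence: 8 steps (from 2 to 13, steps 2 to 9).

**Steps most likely to fail**

Step 8.
- What may go wrong: the bulky chiral carbene may add only slowly to an aldehyde flanked by two ortho oxygens, which would let amine-mediated aldol condensation gain ground. Facial discrimination at the ortho-methoxyaryl ketone may also be poor. A shift of the O5 silyl group to the new carbinol oxygen would not matter, because step 9 clears every silyl group.
- Fallback: separate ring closure from stereo-induction. Setting out from 11, the small achiral carbene from 2-(pentafluorophenyl)-6,7-dihydro-5H-pyrrolo[2,1-c][1,2,4]triazol-2-ium tetrafluoroborate and Et3N in toluene would close ring C to the racemic ketol F1. SmI2 in THF–MeOH at −78 °C would then cleave the C3–OH bond alpha to the ketone and give the racemic isoflavanone F2. Deprotonation with KHMDS in THF at −78 °C is followed by oxidation in the same flask with the antipode of (8,8-dimethoxycamphorylsulfonyl)oxaziridine that matches the 3S series. This Davis oxidation is established for 3-substituted chroman-4-ones and is inert toward the prenyl alkene. It would reinstall the hydroxyl under reagent control and rejoin the route at 12.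

Step 6.
- What may go wrong: under carbonate the newly formed aryloxy ketone may enolise and condense with the neighbouring aldehyde (benzofuran formation), and the second phenol may be alkylated as well.
- Fallback: make O1–C2 by redox condensation in a medium free of carbonate. Setting out from 9, HCO2Na in aqueous EtOH at 60 °C would displace bromide to give the formate ester F3, which is solvolysed in the same pot to the α-hydroxy ketone F4. Mitsunobu etherification of F4 with 4 (PPh3, DIAD, THF, 0 °C to rt) should stop after one hydroxyl, since the remaining chelated phenol reacts sluggishly, and it rejoins the route at 10.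

Step 2.
- What may go wrong: site selectivity of the direct prenylation may be poor, with attack at C5, O-alkylation and double prenylation eroding the throughput and complicating purification.
- Fallback: deliver the prenyl group by a sigmatropic shift instead of an intermolecular alkylation. Setting out from 2, the free O4 hydroxyl would be alkylated with 3-chloro-3-methylbut-1-yne (K2CO3, KI, acetone, reflux) to give the 1,1-dimethylpropargyl ether F5. Semihydrogenation (H2, Pd on CaCO3 poisoned with Pb(OAc)2, quinoline, EtOAc) would give the 1,1-dimethylallyl ether F6. Aromatic Claisen rearrangement (N,N-diethylaniline, 130 °C) would transpose the allyl unit into a linear prenyl group at C3, the ortho position favoured by the chelate-fixed bond order, and rejoin the route at 5.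

**Further compounds**
F1 | step 8 | racemic 5-(tert-butyldimethylsilyloxy)-3-hydroxy-7-methoxy-3-[2-methoxy-3-(3-methylbut-2-en-1-yl)-4-(triisopropylsilyloxy)phenyl]-2,3-dihydro-4H-chromen-4-one | COc1cc(O[Si](C)(C)C(C)(C)C)c2c(c1)OCC(O)(c1ccc(O[Si](C(C)C)(C(C)C)C(C)C)c(CC=C(C)C)c1OC)C2=O
F2 | step 8 | racemic 5-(tert-butyldimethylsilyloxy)-7-methoxy-3-[2-methoxy-3-(3-methylbut-2-en-1-yl)-4-(triisopropylsilyloxy)phenyl]-2,3-dihydro-4H-chromen-4-one (isoflavanone) | COc1cc(O[Si](C)(C)C(C)(C)C)c2c(c1)OCC(c1ccc(O[Si](C(C)C)(C(C)C)C(C)C)c(CC=C(C)C)c1OC)C2=O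
F3 | step 6 | 2-[2-methoxy-3-(3-methylbut-2-en-1-yl)-4-(triisopropylsilyloxy)phenyl]-2-oxoethyl formate | O=COCC(=O)c1ccc(O[Si](C(C)C)(C(C)C)C(C)C)c(CC=C(C)C)c1OC
F4 | step 6 | 2-hydroxy-1-[2-methoxy-3-(3-methylbut-2-en-1-yl)-4-(triisopropylsilyloxy)phenyl]ethan-1-one | OCC(=O)c1ccc(O[Si](C(C)C)(C(C)C)C(C)C)c(CC=C(C)C)c1OC
F5 | step 2 | 1-{2-hydroxy-4-[(2-methylbut-3-yn-2-yl)oxy]phenyl}ethan-1-one | CC(=O)c1ccc(OC(C)(C)C#C)cc1O
F6 | step 2 | 1-{2-hydroxy-4-[(2-methylbut-3-en-2-yl)oxy]phenyl}ethan-1-one | CC(=O)c1ccc(OC(C)(C)C=C)cc1O
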